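**Strategy.** The side chain (C1' = benzylic CH2 … C16') is cut between the alkene carbon C7' and the methylene C8'. The step exploits the unfunctionalised C8'–C10' trimethylene unit that flanks the (E)-C6'=C7' trisubstituted alkene: C8' is the anti-Markovnikov terminus of a vinyl group, C7' an (E)-iodoalkene carbon. One-pot 9-BBN hydroboration of alkene 21 (C8'–C13', both stereocentres set, Weinreb amide as enone precursor) and B-alkyl Suzuki–Miyaura coupling with iodide 14 (arene plus C1'–C7', C5' set) forms the bond with retention of alkene geometry and delivers the complete C1'–C13' chain. Isobutenyl Grignard addition and global desilylation finish the synthesis.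

Key step: step 14

Assumption: (R)-TRIP is taken to deliver the (R)-carbinol in step 5, by analogy with aryl and alkenyl aldehydes (the alkynyl group ranks over the new CH2 as aryl does); should the ynal respond in the opposite sense, (S)-TRIP is used. Compounds 1, 7 and 15 are taken as commercial. TBS = tert-butyldimethylsilyl. Target configuration: 2'E, 5'R, 6'E, 11'S, 12'R.

**Arene building block**

Step 1
Reactants: 1 4-methoxy-2-methylphenol
Product: 3 2-hydroxy-5-methoxy-3-methylbenzaldehyde, via salicyl alcohol 2 (not isolated)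
Conditions: MgCl2, Et3N, (CH2O)n, MeCN, reflux; aq. HCl work-up
Reagents that add atoms: paraformaldehyde (as formaldehyde) C=O
Why: Casnati–Skattebøl ortho-formylation: the magnesium phenoxide directs formaldehyde to the only free ortho position, and the salicyl alcohol is oxidised in situ by a second formaldehyde (Oppenauer-type hydride transfer).

Step 2
Reactants: 3 2-hydroxy-5-methoxy-3-methylbenzaldehyde
Product: 4 2-[(tert-butyldimethylsilyl)oxy]-5-methoxy-3-methylbenzaldehyde
Conditions: TBSCl, imidazole, DMAP (cat.), DMF, rt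
Reagents that add atoms: tert-butyldimethylsilyl chloride CC(C)(C)[Si](C)(C)Cl
Why: Standard phenol silylation; the silyl ether keeps the later benzylic chloride from collapsing to an o-quinone methide and is removable with fluoride at the end.

Step 3
Reactants: 4 2-[(tert-butyldimethylsilyl)oxy]-5-methoxy-3-methylbenzaldehyde
Product: 5 {2-[(tert-butyldimethylsilyl)oxy]-5-methoxy-3-methylphenyl}methanol
Conditions: NaBH4, MeOH/THF, 0 °C, short; aq. NH4Cl
Reagents that add atoms: none
Why: Chemoselective borohydride reduction of the aldehyde; brief reaction at 0 °C and a neutral quench should prevent migration of the aryl silyl group to the benzylic oxygen.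

Step 4
Reactants: 5 {2-[(tert-butyldimethylsilyl)oxy]-5-methoxy-3-methylphenyl}methanol
Product: 6 tert-butyl[2-(chloromethyl)-4-methoxy-6-methylphenoxy]dimethylsilane
Conditions: PPh3, CCl4, CH2Cl2, 0 °C → rt
Reagents that add atoms: carbon tetrachloride ClC(Cl)(Cl)Cl
Why: Appel chlorination converts the benzylic alcohol to the chloride under neutral conditions that spare the aryl silyl ether.

**Left half (arene + C1'–C7')**

Step 5
Reactants: 7 but-2-ynal
Product: 9 (4R)-hepta-1,5-diyn-4-ol, via borate ester 8 (not isolated)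
Conditions: allenylboronic acid pinacol ester, (R)-TRIP (5 mol%), 4 Å MS, toluene, 0 °C; aqueous work-up
Reagents that add atoms: allenylboronic acid pinacol ester C=C=CB1OC(C)(C)C(C)(C)O1
Why: Chiral phosphoric acid-catalysed propargylboration: the allenylboronate adds through a closed six-membered SE2' transition state organised by the catalyst, which should select one aldehyde face and set C5' as R.

Step 6
Reactants: 9 (4R)-hepta-1,5-diyn-4-ol
Product: 10 tert-butyl[(4R)-hepta-1,5-diyn-4-yloxy]dimethylsilane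
Conditions: TBSCl, imidazole, DMF, rt
Reagents that add atoms: tert-butyldimethylsilyl chloride CC(C)(C)[Si](C)(C)Cl
Why: Silylation of the secondary alcohol removes the O–H that would consume Me3Al and Schwartz reagent.

Step 7
Reactants: 10 tert-butyl[(4R)-hepta-1,5-diyn-4-yloxy]dimethylsilane; 6 tert-butyl[2-(chloromethyl)-4-methoxy-6-methylphenoxy]dimethylsilane
Product: 12 tert-butyl{2-[(2E,5R)-5-(tert-butyldimethylsilyloxy)-3-methyloct-2-en-6-yn-1-yl]-4-methoxy-6-methylphenoxy}dimethylsilane, via alkenylalane 11 (not isolated)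
Conditions: Me3Al, Cp2ZrCl2 (25 mol%), CH2Cl2, 0 °C → rt; volatiles removed, THF; then 6, Pd(PPh3)4 (5 mol%), rt
Reagents that add atoms: trimethylaluminium C[Al](C)C
Why: Negishi Zr-catalysed methylalumination adds Me–Al syn across the terminal alkyne only (the internal propynyl unit reacts far more slowly), with methyl on the internal carbon; Pd-catalysed alkenyl–benzyl coupling then proceeds with retention and fixes the (E)-C2'=C3' geometry.

Step 8
Reactants: 12 tert-butyl{2-[(2E,5R)-5-(tert-butyldimethylsilyloxy)-3-methyloct-2-en-6-yn-1-yl]-4-methoxy-6-methylphenoxy}dimethylsilane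
Product: 14 tert-butyl{2-[(2E,5R,6E)-5-(tert-butyldimethylsilyloxy)-7-iodo-3-methylocta-2,6-dien-1-yl]-4-methoxy-6-methylphenoxy}dimethylsilane, via alkenylzirconocene 13 (not isolated)
Conditions: Cp2Zr(H)Cl (2.5 equiv), THF, 50 °C; then I2, THF, 0 °C, dark
Reagents that add atoms: iodine II
Why: Schwartz hydrozirconation is syn and, with excess reagent at 50 °C, equilibrates zirconium to the methyl-bearing carbon C7', away from the branched silyloxy carbon; iodinolysis with retention should give the (E)-iodoalkene, the trisubstituted alkene being inert.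

**Right half (C8'–C13')**

Step 9
Reactants: 15 (E)-but-2-en-1-ol
Product: 16 [(2S,3S)-3-methyloxiran-2-yl]methanol
Conditions: t-BuOOH, Ti(OiPr)4 (cat.), L-(+)-DIPT (cat.), 4 Å MS, CH2Cl2, −20 °C; non-aqueous work-up
Reagents that add atoms: tert-butyl hydroperoxide CC(C)(C)OO
Why: Sharpless asymmetric epoxidation; L-(+)-tartrate delivers oxygen to the face that gives the (2S,3S)-epoxide, which fixes C12' and, before its inversion in step 11, C11'.

Step 10
Reactants: 16 [(2S,3S)-3-methyloxiran-2-yl]methanol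
Product: 18 (2R,3S)-3-methyloxirane-2-carboxylic acid, via epoxy aldehyde 17 (not isolated)
Conditions: RuCl3·xH2O (cat.), NaIO4, CCl4/MeCN/H2O, rt
Reagents that add atoms: sodium periodate [Na+].[O-]I(=O)(=O)=O; water O
Why: Sharpless RuO4 oxidation takes the primary alcohol to the acid and is known to leave 2,3-epoxides intact; the C2 descriptor changes to R by priority only.

Step 11
Reactants: 18 (2R,3S)-3-methyloxirane-2-carboxylic acid
Product: 19 (2R,3S)-2-hydroxy-3-methylhex-5-enoic acid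
Conditions: allylMgBr (3 equiv), CuI (10 mol%), THF, −40 → 0 °C; then 1 M HCl
Reagents that add atoms: allylmagnesium bromide C=CC[Mg]Br
Why: Copper-catalysed SN2 opening of the 2,3-epoxy carboxylate at C3 (C2 is deactivated by the adjacent carboxylate) with inversion should turn the trans-epoxide into the syn C11'-methyl/C12'-hydroxyl array (11'S,12'R).

Step 12
Reactants: 19 (2R,3S)-2-hydroxy-3-methylhex-5-enoic acid
Product: 20 (2R,3S)-2-hydroxy-N-methoxy-N,3-dimethylhex-5-enamide
Conditions: MeNH(OMe)·HCl, EDC·HCl, HOBt (cat.), N-methylmorpholine, CH2Cl2, 0 °C → rt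
Reagents that add atoms: N,O-dimethylhydroxylamine hydrochloride CNOC.Cl
Why: Carbodiimide amidation gives the Weinreb amide as latent C13' ketone; the amine out-competes the free secondary hydroxyl for the activated acid.

Step 13
Reactants: 20 (2R,3S)-2-hydroxy-N-methoxy-N,3-dimethylhex-5-enamide
Product: 21 (2R,3S)-2-[(tert-butyldimethylsilyl)oxy]-N-methoxy-N,3-dimethylhex-5-enamide
Conditions: TBSOTf, 2,6-lutidine, CH2Cl2, 0 °C
Reagents that add atoms: tert-butyldimethylsilyl triflate CC(C)(C)[Si](C)(C)OS(=O)(=O)C(F)(F)F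
Why: Silyl triflate silylation of the hindered secondary alcohol protects it before hydroboration and Grignard addition.

**Union and completion**

Step 14
Reactants: 21 (2R,3S)-2-[(tert-butyldimethylsilyl)oxy]-N-methoxy-N,3-dimethylhex-5-enamide; 14 tert-butyl{2-[(2E,5R,6E)-5-(tert-butyldimethylsilyloxy)-7-iodo-3-methylocta-2,6-dien-1-yl]-4-methoxy-6-methylphenoxy}dimethylsilane
Product: 23 (2R,3S,7E,9R,11E)-2,9-bis(tert-butyldimethylsilyloxy)-13-{2-[(tert-butyldimethylsilyl)oxy]-5-methoxy-3-methylphenyl}-N-methoxy-N,3,7,11-tetramethyltrideca-7,11-dienamide, via B-alkyl-9-BBN 22 (not isolated)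
Conditions: 21 (1.5 equiv), 9-BBN, THF, rt; then 3 M aq. K3PO4, 14, Pd(dppf)Cl2 (cat.), AsPh3 (cat.), DMF, rt, dark
Reagents that add atoms: none
Why: 9-BBN adds anti-Markovnikov to the only alkene of 21 (a monosubstituted vinyl group; the hindered Weinreb amide is inert at rt) and places boron on C8'; aqueous phosphate turns 22 into a hydroxyborate that transmetalates to the alkenyl-Pd(II) iodide from oxidative addition of 14, and reductive elimination forms C7'–C8'. The closest known reaction type is the B-alkyl Suzuki–Miyaura coupling of (E)-2-iodoalk-2-enes used for trisubstituted alkenes. No ring is closed and no stereocentre is created; C5', C11' and C12' are remote spectators. The selectivity needed is retention of the (E)-C6'=C7' geometry, inherent to oxidative addition and reductive elimination at sp2 carbon, and coupling faster than β-hydride elimination of the primary alkyl–Pd species, which the wide-bite-angle dppf ligand with AsPh3 should secure. Quenching excess 9-BBN with the aqueous base before 14 is added keeps borane away from the iodoalkene.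

Step 15
Reactants: 23 (2R,3S,7E,9R,11E)-2,9-bis(tert-butyldimethylsilyloxy)-13-{2-[(tert-butyldimethylsilyl)oxy]-5-methoxy-3-methylphenyl}-N-methoxy-N,3,7,11-tetramethyltrideca-7,11-dienamide
Product: 25 tert-butyl{2-[(2E,5R,6E,11S,12R)-5,12-bis(tert-butyldimethylsilyloxy)-3,7,11,15-tetramethyl-13-oxohexadeca-2,6,14-trien-1-yl]-4-methoxy-6-methylphenoxy}dimethylsilane, via magnesium hemiaminal 24 (not isolated)
Conditions: 2-methylprop-1-enylmagnesium bromide (3 equiv), THF, 0 °C → rt; cold aq. NH4Cl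
Reagents that add atoms: 2-methylprop-1-enylmagnesium bromide CC(C)=C[Mg]Br
Why: Weinreb ketone synthesis: the stable five-membered magnesium chelate prevents over-addition and releases the α'-silyloxy enone on quench, while silyl ethers and alkenes are inert to the Grignard reagent.

Step 16
Reactants: 25 tert-butyl{2-[(2E,5R,6E,11S,12R)-5,12-bis(tert-butyldimethylsilyloxy)-3,7,11,15-tetramethyl-13-oxohexadeca-2,6,14-trien-1-yl]-4-methoxy-6-methylphenoxy}dimethylsilane
Product: 26 4-methoxy-2-methyl-6-[(2E,5R,6E,11S,12R)-5,12-dihydroxy-3,7,11,15-tetramethyl-13-oxohexadeca-2,6,14-trien-1-yl]phenol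
Conditions: HF·pyridine, pyridine, THF, 0 °C → rt; aq. NaHCO3
Reagents that add atoms: none
Why: Buffered fluoride desilylation should cleave the two secondary and the aryl silyl ether without the basic conditions that could epimerise C12' or trigger oxa-Michael closure of the α'-hydroxy enone.

**Compound list**

1 | 4-methoxy-2-methylphenol | COc1ccc(O)c(C)c1 | starting material
2 | 2-(hydroxymethyl)-4-methoxy-6-methylphenol (formed as its magnesium phenoxide) | COc1cc(C)c(O)c(CO)c1 | intermediate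
3 | 2-hydroxy-5-methoxy-3-methylbenzaldehyde | COc1cc(C)c(O)c(C=O)c1 | intermediate
4 | 2-[(tert-butyldimethylsilyl)oxy]-5-methoxy-3-methylbenzaldehyde | COc1cc(C)c(O[Si](C)(C)C(C)(C)C)c(C=O)c1 | intermediate
5 | {2-[(tert-butyldimethylsilyl)oxy]-5-methoxy-3-methylphenyl}methanol | COc1cc(C)c(O[Si](C)(C)C(C)(C)C)c(CO)c1 | intermediate
6 | tert-butyl[2-(chloromethyl)-4-methoxy-6-methylphenoxy]dimethylsilane | COc1cc(C)c(O[Si](C)(C)C(C)(C)C)c(CCl)c1 | intermediate
7 | but-2-ynal | CC#CC=O | starting material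
8 | 2-[(4R)-hepta-1,5-diyn-4-yloxy]-4,4,5,5-tetramethyl-1,3,2-dioxaborolane | C#CC[C@@H](OB1OC(C)(C)C(C)(C)O1)C#CC | intermediate
9 | (4R)-hepta-1,5-diyn-4-ol | C#CC[C@@H](O)C#CC | intermediate
10 | tert-butyl[(4R)-hepta-1,5-diyn-4-yloxy]dimethylsilane | C#CC[C@@H](O[Si](C)(C)C(C)(C)C)C#CC | intermediate
11 | [(1E,4R)-4-(tert-butyldimethylsilyloxy)-2-methylhept-1-en-5-yn-1-yl]dimethylalane | C[Al](C)/C=C(\C)C[C@@H](O[Si](C)(C)C(C)(C)C)C#CC | intermediate
12 | tert-butyl{2-[(2E,5R)-5-(tert-butyldimethylsilyloxy)-3-methyloct-2-en-6-yn-1-yl]-4-methoxy-6-methylphenoxy}dimethylsilane | COc1cc(C)c(O[Si](C)(C)C(C)(C)C)c(C/C=C(\C)C[C@@H](O[Si](C)(C)C(C)(C)C)C#CC)c1 | intermediate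
13 | chlorobis(cyclopentadienyl){(2E,4R,6E)-4-(tert-butyldimethylsilyloxy)-8-[2-(tert-butyldimethylsilyloxy)-5-methoxy-3-methylphenyl]-6-methylocta-2,6-dien-2-yl}zirconium (Cp rings drawn σ-bonded) | COc1cc(C)c(O[Si](C)(C)C(C)(C)C)c(C/C=C(\C)C[C@@H](O[Si](C)(C)C(C)(C)C)/C=C(\C)[Zr](Cl)(C2C=CC=C2)C2C=CC=C2)c1 | intermediate
14 | tert-butyl{2-[(2E,5R,6E)-5-(tert-butyldimethylsilyloxy)-7-iodo-3-methylocta-2,6-dien-1-yl]-4-methoxy-6-methylphenoxy}dimethylsilane | COc1cc(C)c(O[Si](C)(C)C(C)(C)C)c(C/C=C(\C)C[C@@H](O[Si](C)(C)C(C)(C)C)/C=C(\C)I)c1 | intermediate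
15 | (E)-but-2-en-1-ol | C/C=C/CO | starting material
16 | [(2S,3S)-3-methyloxiran-2-yl]methanol | C[C@@H]1O[C@H]1CO | intermediate
17 | (2R,3S)-3-methyloxirane-2-carbaldehyde | C[C@@H]1O[C@H]1C=O | intermediate
18 | (2R,3S)-3-methyloxirane-2-carboxylic acid | C[C@@H]1O[C@H]1C(=O)O | intermediate
19 | (2R,3S)-2-hydroxy-3-methylhex-5-enoic acid | C=CC[C@H](C)[C@@H](O)C(=O)O | intermediate
20 | (2R,3S)-2-hydroxy-N-methoxy-N,3-dimethylhex-5-enamide | C=CC[C@H](C)[C@@H](O)C(=O)N(C)OC | intermediate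
21 | (2R,3S)-2-[(tert-butyldimethylsilyl)oxy]-N-methoxy-N,3-dimethylhex-5-enamide | C=CC[C@H](C)[C@@H](O[Si](C)(C)C(C)(C)C)C(=O)N(C)OC | intermediate
22 | (2R,3S)-6-(9-borabicyclo[3.3.1]nonan-9-yl)-2-[(tert-butyldimethylsilyl)oxy]-N-methoxy-N,3-dimethylhexanamide | B1(CCC[C@H](C)[C@@H](O[Si](C)(C)C(C)(C)C)C(=O)N(C)OC)C2CCCC1CCC2 | intermediate
23 | (2R,3S,7E,9R,11E)-2,9-bis(tert-butyldimethylsilyloxy)-13-{2-[(tert-butyldimethylsilyl)oxy]-5-methoxy-3-methylphenyl}-N-methoxy-N,3,7,11-tetramethyltrideca-7,11-dienamide | COc1cc(C)c(O[Si](C)(C)C(C)(C)C)c(C/C=C(\C)C[C@@H](O[Si](C)(C)C(C)(C)C)/C=C(\C)CCC[C@H](C)[C@@H](O[Si](C)(C)C(C)(C)C)C(=O)N(C)OC)c1 | intermediate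
24 | tetrahedral adduct of 23: C13' carries OMgBr, N(OMe)Me and the 2-methylprop-1-enyl group | COc1cc(C)c(O[Si](C)(C)C(C)(C)C)c(C/C=C(\C)C[C@@H](O[Si](C)(C)C(C)(C)C)/C=C(\C)CCC[C@H](C)[C@@H](O[Si](C)(C)C(C)(C)C)C(O[Mg]Br)(N(C)OC)C=C(C)C)c1 | intermediate
25 | tert-butyl{2-[(2E,5R,6E,11S,12R)-5,12-bis(tert-butyldimethylsilyloxy)-3,7,11,15-tetramethyl-13-oxohexadeca-2,6,14-trien-1-yl]-4-methoxy-6-methylphenoxy}dimethylsilane | COc1cc(C)c(O[Si](C)(C)C(C)(C)C)c(C/C=C(\C)C[C@@H](O[Si](C)(C)C(C)(C)C)/C=C(\C)CCC[C@H](C)[C@@H](O[Si](C)(C)C(C)(C)C)C(=O)C=C(C)C)c1 | intermediate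
26 | 4-methoxy-2-methyl-6-[(2E,5R,6E,11S,12R)-5,12-dihydroxy-3,7,11,15-tetramethyl-13-oxohexadeca-2,6,14-trien-1-yl]phenol | COc1cc(C)c(O)c(C/C=C(\C)C[C@@H](O)/C=C(\C)CCC[C@H](C)[C@@H](O)C(=O)C=C(C)C)c1 | target

**Count.** Total steps: 16. Longest linear sequence: 9 steps (1, 2, 3, 4, 7, 8, 14, 15, 16).

**Steps most likely to fail**

Step 11. The allyl nucleophile may attack C2 or the carboxylate instead of C3, and the small water-soluble acids 18 and 19 may be lost on isolation. The fallback sets out from 16 and returns at 21; it moves the regiocontrol to an ether-directed opening and builds the acid afterwards. Alcohol 16 is etherified (NaH, 4-methoxybenzyl chloride, Bu4NI, THF) to (2S,3S)-2-{[(4-methoxybenzyl)oxy]methyl}-3-methyloxirane F1. AllylMgBr/CuI should open F1 at the methyl-bearing C3, since the alkoxymethyl group deactivates C2, to give (2R,3S)-1-[(4-methoxybenzyl)oxy]-3-methylhex-5-en-2-ol F2. TBSOTf/2,6-lutidine gives tert-butyl{[(2R,3S)-1-[(4-methoxybenzyl)oxy]-3-methylhex-5-en-2-yl]oxy}dimethylsilane F3. DDQ (CH2Cl2, pH 7 buffer) frees (2R,3S)-2-[(tert-butyldimethylsilyl)oxy]-3-methylhex-5-en-1-ol F4. Dess–Martin oxidation gives (2R,3S)-2-[(tert-butyldimethylsilyl)oxy]-3-methylhex-5-enal F5, and Pinnick oxidation (NaClO2, 2-methylbut-2-ene) gives (2R,3S)-2-[(tert-butyldimethylsilyl)oxy]-3-methylhex-5-enoic acid F6. EDC coupling of F6 with MeNH(OMe)·HCl gives 21.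

Step 7. Aluminium Lewis acids may ionise the electron-rich benzylic chloride (self-alkylation, methyl transfer) faster than palladium couples it. The fallback sets out from 10 and 6 and returns at 12; it reverses the polarity of the C1'–C2' union. Alane 11, made from 10 as before, is quenched with iodine to tert-butyl{[(1E,4R)-1-iodo-2-methylhept-1-en-5-yn-4-yl]oxy}dimethylsilane F7. Chloride 6 is converted with zinc dust and LiCl in THF into {2-[(tert-butyldimethylsilyl)oxy]-5-methoxy-3-methylbenzyl}zinc chloride F8. Pd-catalysed Negishi coupling of F8 with F7 (Pd(OAc)2/SPhos, THF) gives 12 in the absence of aluminium species.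

Step 5. The catalyst may discriminate the faces of the slim ynal poorly (low enantiomeric purity), and the small diynol may be lost through volatility. The fallback sets out from 6 and returns at 12; it sets C5' by ketone reduction after the arene is attached. Commercial tert-butyl(but-3-yn-1-yloxy)dimethylsilane is methylaluminated (Me3Al, Cp2ZrCl2) to [(1E)-4-(tert-butyldimethylsilyloxy)-2-methylbut-1-en-1-yl]dimethylalane F9 and coupled with 6 (Pd(PPh3)4) to tert-butyl{2-[(2E)-5-(tert-butyldimethylsilyloxy)-3-methylpent-2-en-1-yl]-4-methoxy-6-methylphenoxy}dimethylsilane F10. PPTS in MeOH removes only the primary alkyl silyl ether to give (3E)-5-{2-[(tert-butyldimethylsilyl)oxy]-5-methoxy-3-methylphenyl}-3-methylpent-3-en-1-ol F11. Dess–Martin oxidation gives (3E)-5-{2-[(tert-butyldimethylsilyl)oxy]-5-methoxy-3-methylphenyl}-3-methylpent-3-enal F12. Prop-1-ynylmagnesium bromide gives racemic (6E)-8-{2-[(tert-butyldimethylsilyl)oxy]-5-methoxy-3-methylphenyl}-6-methyloct-6-en-2-yn-4-ol F13, and Dess–Martin oxidation gives (6E)-8-{2-[(tert-butyldimethylsilyl)oxy]-5-methoxy-3-methylphenyl}-6-methyloct-6-en-2-yn-4-one F14. Noyori transfer hydrogenation (RuCl[(R,R)-TsDPEN](p-cymene), i-PrOH; catalyst enantiomer chosen for the R alcohol) should give (4R,6E)-8-{2-[(tert-butyldimethylsilyl)oxy]-5-methoxy-3-methylphenyl}-6-methyloct-6-en-2-yn-4-ol F15. TBSOTf/2,6-lutidine then gives 12.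

**Further compounds**

F1 | step 11 | (2S,3S)-2-{[(4-methoxybenzyl)oxy]methyl}-3-methyloxirane | C[C@@H]1O[C@H]1COCc1ccc(OC)cc1
F2 | step 11 | (2R,3S)-1-[(4-methoxybenzyl)oxy]-3-methylhex-5-en-2-ol | C=CC[C@H](C)[C@@H](O)COCc1ccc(OC)cc1
F3 | step 11 | tert-butyl{[(2R,3S)-1-[(4-methoxybenzyl)oxy]-3-methylhex-5-en-2-yl]oxy}dimethylsilane | C=CC[C@H](C)[C@@H](O[Si](C)(C)C(C)(C)C)COCc1ccc(OC)cc1
F4 | step 11 | (2R,3S)-2-[(tert-butyldimethylsilyl)oxy]-3-methylhex-5-en-1-ol | C=CC[C@H](C)[C@@H](O[Si](C)(C)C(C)(C)C)CO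
F5 | step 11 | (2R,3S)-2-[(tert-butyldimethylsilyl)oxy]-3-methylhex-5-enal | C=CC[C@H](C)[C@@H](O[Si](C)(C)C(C)(C)C)C=O
F6 | step 11 | (2R,3S)-2-[(tert-butyldimethylsilyl)oxy]-3-methylhex-5-enoic acid | C=CC[C@H](C)[C@@H](O[Si](C)(C)C(C)(C)C)C(=O)O
F7 | step 7 | tert-butyl{[(1E,4R)-1-iodo-2-methylhept-1-en-5-yn-4-yl]oxy}dimethylsilane | I/C=C(\C)C[C@@H](O[Si](C)(C)C(C)(C)C)C#CC
F8 | step 7 | {2-[(tert-butyldimethylsilyl)oxy]-5-methoxy-3-methylbenzyl}zinc chloride | COc1cc(C)c(O[Si](C)(C)C(C)(C)C)c(C[Zn]Cl)c1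
F9 | step 5 | [(1E)-4-(tert-butyldimethylsilyloxy)-2-methylbut-1-en-1-yl]dimethylalane | C[Al](C)/C=C(\C)CCO[Si](C)(C)C(C)(C)C
F10 | step 5 | tert-butyl{2-[(2E)-5-(tert-butyldimethylsilyloxy)-3-methylpent-2-en-1-yl]-4-methoxy-6-methylphenoxy}dimethylsilane | COc1cc(C)c(O[Si](C)(C)C(C)(C)C)c(C/C=C(\C)CCO[Si](C)(C)C(C)(C)C)c1
F11 | step 5 | (3E)-5-{2-[(tert-butyldimethylsilyl)oxy]-5-methoxy-3-methylphenyl}-3-methylpent-3-en-1-ol | COc1cc(C)c(O[Si](C)(C)C(C)(C)C)c(C/C=C(\C)CCO)c1
F12 | step 5 | (3E)-5-{2-[(tert-butyldimethylsilyl)oxy]-5-methoxy-3-methylphenyl}-3-methylpent-3-enal | COc1cc(C)c(O[Si](C)(C)C(C)(C)C)c(C/C=C(\C)CC=O)c1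
F13 | step 5 | racemic (6E)-8-{2-[(tert-butyldimethylsilyl)oxy]-5-methoxy-3-methylphenyl}-6-methyloct-6-en-2-yn-4-ol | COc1cc(C)c(O[Si](C)(C)C(C)(C)C)c(C/C=C(\C)CC(O)C#CC)c1
F14 | step 5 | (6E)-8-{2-[(tert-butyldimethylsilyl)oxy]-5-methoxy-3-methylphenyl}-6-methyloct-6-en-2-yn-4-one | COc1cc(C)c(O[Si](C)(C)C(C)(C)C)c(C/C=C(\C)CC(=O)C#CC)c1
F15 | step 5 | (4R,6E)-8-{2-[(tert-butyldimethylsilyl)oxy]-5-methoxy-3-methylphenyl}-6-methyloct-6-en-2-yn-4-ol | COc1cc(C)c(O[Si](C)(C)C(C)(C)C)c(C/C=C(\C)C[C@@H](O)C#CC)c1
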